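**Retrosynthetic overview**

1. Ring C is opened at O1–C2. The target is (2S)-pinocembrin carrying a (6-ethyl-4-hydroxy-5-methyl-2-pyron-3-yl)methyl group on C8, and it goes back to the 2′,4′,6′-trihydroxy-3′-(pyronylmethyl)chalcone 14 (asymmetric oxa-Michael closure in the forward sense).
2. The route rests on ring A. Its carbons C8a, C8, C7, C6, C5 and C4a carry oxygen on C8a, C7 and C5 and carbon branches on C8 and C4a. This is the folding pattern of a 2-substituted 3,5,7-triketo ester, the open form of a 3-substituted 6-(cinnamoylmethyl)-4-hydroxy-2-pyrone. Cutting C4a–C8a (Claisen) leads to the methylene-bis-pyrone 12.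
3. The methylene bridge of 12 is cut at C3 of the cinnamoylmethyl pyrone, giving pyrone 10 and the Mannich salt 6 of 6-ethyl-4-hydroxy-5-methyl-2-pyrone 5.
4. Pyrone 10 comes from the dianion of triacetic acid lactone and a cinnamoyl Weinreb amide; pyrone 5 from the silyl enol ether of pentan-3-one and malonyl dichloride.
5. Ring order: the pyrone ring of 5 (step 2; the pyrone of 10 is bought), then ring A (step 6), then ring C (step 7).

Key step: step 6

Remark on the chemistry: the thiourea of step 7, quinine- or quinidine-derived, is chosen so that it delivers the 2S product; analysis shows the sense of induction, and the conditions are the same for either pseudo-enantiomer.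

**Route**

Step 1
Reactants: 1 pentan-3-one
Product: 2 (E)-3-(trimethylsilyloxy)pent-2-ene
Conditions: LiN(iPr)2 (1.05 equiv), THF, −78 °C; Me3SiCl, −78 °C → rt; distillation
Reagents that add atoms: chlorotrimethylsilane, C[Si](C)(C)Cl
Why: Kinetic deprotonation of the symmetrical ketone should give mainly the E lithium enolate, which is silylated on oxygen; any Z isomer is carried along because the double-bond geometry disappears in step 2.

Step 2
Reactants: 2 (E)-3-(trimethylsilyloxy)pent-2-ene, 3 malonyl dichloride
Product: 5 6-ethyl-4-hydroxy-5-methyl-2H-pyran-2-one, via diketo acid chloride 4 (not isolated)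
Conditions: Et2O, −78 °C → rt
Reagents that add atoms: none
Why: Acylation of silyl enol ethers with malonyl dichloride is an established 4-hydroxy-2-pyrone synthesis: C-acylation at the enol carbon with loss of Me3SiCl gives 4, whose ketone enol oxygen closes the six-membered lactone on the second acid chloride with loss of HCl, placing ethyl on C6 and methyl on C5.

Step 3
Reactants: 5 6-ethyl-4-hydroxy-5-methyl-2H-pyran-2-one
Product: 6 1-(6-ethyl-4-hydroxy-5-methyl-2-oxo-2H-pyran-3-yl)-N,N-dimethylmethanaminium iodide
Conditions: Me2N=CH2+ I− (1.05 equiv), CH2Cl2, 0 °C → rt; filtration of the precipitated salt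
Reagents that add atoms: N,N-dimethylmethyleneiminium iodide (Eschenmoser's salt), C=[N+](C)C.[I-]
Why: Mannich aminomethylation with a preformed iminium salt occurs at C3, the only unsubstituted nucleophilic carbon of the enolic pyrone, and avoids free formaldehyde and thus the symmetrical methylene dimer; the product separates as its hydroiodide, in which the protonated pyrone cannot eliminate the amine.

Step 4
Reactants: 7 4-hydroxy-6-methyl-2H-pyran-2-one (triacetic acid lactone), 8 (E)-N-methoxy-N-methyl-3-phenylprop-2-enamide
Product: 10 4-hydroxy-6-[(E)-2-oxo-4-phenylbut-3-enyl]-2H-pyran-2-one, via dilithiated pyrone 9 (not isolated)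
Conditions: LiN(iPr)2 (2.1 equiv), THF, −78 → −30 °C; 8, −78 → 0 °C; 1 M HCl
Reagents that add atoms: none
Why: Double deprotonation of 7 gives the O,C-dianion, which reacts at its exocyclic carbon terminus, and acylation with the Weinreb amide proceeds by 1,2-addition to a chelated tetrahedral adduct that survives until the acidic quench, so double addition and proton exchange with the product are avoided and conjugate addition to the cinnamoyl unit is less likely than with the simple ester.

Step 5
Reactants: 6 1-(6-ethyl-4-hydroxy-5-methyl-2-oxo-2H-pyran-3-yl)-N,N-dimethylmethanaminium iodide, 10 4-hydroxy-6-[(E)-2-oxo-4-phenylbut-3-enyl]-2H-pyran-2-one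
Product: 12 3-[(6-ethyl-4-hydroxy-5-methyl-2-oxo-2H-pyran-3-yl)methyl]-4-hydroxy-6-[(E)-2-oxo-4-phenylbut-3-enyl]-2H-pyran-2-one, via methylidene pyrandione 11 (not isolated)
Conditions: 6 (1.0 equiv), 10 (1.1 equiv), NaOAc (1.2 equiv), MeCN–AcOH (10:1), rt → 40 °C; then 1 M HCl
Reagents that add atoms: none
Why: In the acetate buffer the zwitterionic form of the Mannich base loses dimethylamine (E1cB) to the exocyclic enone 11, a far stronger Michael acceptor than the styryl ketone of 10, and C3 of the 4-hydroxypyrone 10 adds to it in the well-known methylene bridging of 4-hydroxy-pyrones and -coumarins; the weakly acidic medium keeps the liberated amine protonated so that it does not add to the enone.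

Step 6
Reactants: 12 3-[(6-ethyl-4-hydroxy-5-methyl-2-oxo-2H-pyran-3-yl)methyl]-4-hydroxy-6-[(E)-2-oxo-4-phenylbut-3-enyl]-2H-pyran-2-one
Product: 14 (E)-1-{3-[(6-ethyl-4-hydroxy-5-methyl-2-oxo-2H-pyran-3-yl)methyl]-2,4,6-trihydroxyphenyl}-3-phenylprop-2-en-1-one, via triketo ester 13 (not isolated)
Conditions: Mg(OMe)2 (8 equiv, freshly made from Mg turnings), MeOH, reflux, Ar, dark; then poured into ice-cold 1 M HCl, EtOAc extraction
Reagents that add atoms: none
Why: Excess Mg(OMe)2 turns both pyrones into magnesium pyronates, and methanolysis of the lactone that carries the cinnamoylmethyl arm gives the chelated triketo ester 13; its C6 methylene, lying between two ketones, then acylates itself on the ester carbon C1, methoxide leaves and the cyclohexanetrione enolises, so that C4a–C8a is made and ring A appears as the acylphloroglucinol of chalcone 14. The closest known reaction is the Mg(OMe)2-mediated biomimetic Claisen recyclisation of 6-(2-oxoalkyl)-4-hydroxy-2-pyrones to acylphloroglucinols. Ring A closes in the 6-exo-trig mode (the ester C=O is exocyclic to the new six-membered ring) and no stereocentre is formed. The step needs Claisen over aldol selectivity: the aldol alternative would join the ester α-carbon, which here bears the pyronylmethyl group, to the C7 ketone and create a quaternary carbon that cannot aromatise, so it stays reversible while the Claisen product is drained by aromatisation. It also needs selectivity between the two pyrones: the fully substituted pyrone has no acylmethyl arm and its open form would be a poorly enolised, weakly chelated 4-methyl-3,5-dioxo ester, so it should remain as the pyronate and could in any case only return to the same ring. Keeping every acidic site deprotonated should also suppress retro-Michael scission of the methylene bridge, and the cold acidic quench releases the chalcone before it can cyclise.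

Step 7
Reactants: 14 (E)-1-{3-[(6-ethyl-4-hydroxy-5-methyl-2-oxo-2H-pyran-3-yl)methyl]-2,4,6-trihydroxyphenyl}-3-phenylprop-2-en-1-one
Product: 15 (2S)-8-[(6-ethyl-4-hydroxy-5-methyl-2-oxo-2H-pyran-3-yl)methyl]-5,7-dihydroxy-2-phenyl-2,3-dihydro-4H-chromen-4-one
Conditions: 1-[3,5-bis(trifluoromethyl)phenyl]-3-(6′-methoxycinchonan-9-yl)thiourea (20 mol %; 9-epi-quinine or 9-epi-quinidine pseudo-enantiomer, chosen for the configuration of 15), THF–toluene, −20 → 0 °C, dark; aq. citric acid wash; SiO2 chromatography; recrystallisation
Reagents that add atoms: none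
Why: Bifunctional cinchona thiourea catalysis is a known way to close 2′-hydroxychalcones to flavanones by a 6-endo-trig oxa-Michael addition: the thiourea binds the enone carbonyl, the quinuclidine (expected here to pair with the acidic pyrone hydroxyl, whose pyronate lies next to the 2′-hydroxyl and can relay the proton) acts as general base, and the catalyst presents one face of the β-carbon to the phenol oxygen, which should set C2 as S; closure through the 6′-hydroxyl gives the 6-substituted regioisomer, which is removed by chromatography, and the product sees no base afterwards so that C2 is not scrambled by ring opening.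

**Compound list**

1 | pentan-3-one | CCC(=O)CC | starting material
2 | (E)-3-(trimethylsilyloxy)pent-2-ene (expected major isomer; the Z isomer reacts alike) | C/C=C(/O[Si](C)(C)C)CC | intermediate
3 | malonyl dichloride | O=C(Cl)CC(=O)Cl | starting material
4 | 4-methyl-3,5-dioxoheptanoyl chloride (racemic, not isolated) | CCC(=O)C(C)C(=O)CC(=O)Cl | intermediate
5 | 6-ethyl-4-hydroxy-5-methyl-2H-pyran-2-one | CCc1oc(=O)cc(O)c1C | intermediate
6 | 1-(6-ethyl-4-hydroxy-5-methyl-2-oxo-2H-pyran-3-yl)-N,N-dimethylmethanaminium iodide | CCc1oc(=O)c(C[NH+](C)C)c(O)c1C.[I-] | intermediate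
7 | 4-hydroxy-6-methyl-2H-pyran-2-one (triacetic acid lactone) | Cc1cc(O)cc(=O)o1 | starting material
8 | (E)-N-methoxy-N-methyl-3-phenylprop-2-enamide | CON(C)C(=O)/C=C/c1ccccc1 | starting material
9 | dilithium salt of the O,C-dianion of 7 (4-oxido, 6-CH2 carbanion; not isolated) | [Li+].[Li+].[CH2-]c1cc([O-])cc(=O)o1 | intermediate
10 | 4-hydroxy-6-[(E)-2-oxo-4-phenylbut-3-enyl]-2H-pyran-2-one | O=C(Cc1cc(O)cc(=O)o1)/C=C/c1ccccc1 | intermediate
11 | 6-ethyl-5-methyl-3-methylidene-2H-pyran-2,4(3H)-dione (not isolated) | CCC1=C(C)C(=O)C(=C)C(=O)O1 | intermediate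
12 | 3-[(6-ethyl-4-hydroxy-5-methyl-2-oxo-2H-pyran-3-yl)methyl]-4-hydroxy-6-[(E)-2-oxo-4-phenylbut-3-enyl]-2H-pyran-2-one | CCc1oc(=O)c(Cc2c(O)cc(CC(=O)/C=C/c3ccccc3)oc2=O)c(O)c1C | intermediate
13 | methyl (E)-2-[(6-ethyl-4-hydroxy-5-methyl-2-oxo-2H-pyran-3-yl)methyl]-3,5,7-trioxo-9-phenylnon-8-enoate (magnesium chelate in the flask, drawn as the neutral keto form, C2 racemic; not isolated) | CCc1oc(=O)c(CC(C(=O)OC)C(=O)CC(=O)CC(=O)/C=C/c2ccccc2)c(O)c1C | intermediate
14 | (E)-1-{3-[(6-ethyl-4-hydroxy-5-methyl-2-oxo-2H-pyran-3-yl)methyl]-2,4,6-trihydroxyphenyl}-3-phenylprop-2-en-1-one | CCc1oc(=O)c(Cc2c(O)cc(O)c(C(=O)/C=C/c3ccccc3)c2O)c(O)c1C | intermediate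
15 | (2S)-8-[(6-ethyl-4-hydroxy-5-methyl-2-oxo-2H-pyran-3-yl)methyl]-5,7-dihydroxy-2-phenyl-2,3-dihydro-4H-chromen-4-one | CCc1oc(=O)c(Cc2c(O)cc(O)c3c2O[C@H](c2ccccc2)CC3=O)c(O)c1C | target

**Step count**

Total: 7 steps. Longest linear sequence: 6 steps (steps 1, 2, 3, 5, 6, 7).

**Steps most likely to fail**

Step 6. Methanolysis of the second pyrone ring that does not reverse, base-induced scission or scrambling of the methylene bridge, or addition of methoxide to the enone may compete with the Claisen closure. The fallback reverses the order of bridging and recyclisation. Pyrone 10 alone is treated with Mg(OMe)2 in refluxing MeOH, the directly precedented mono-pyrone case, and should give (E)-3-phenyl-1-(2,4,6-trihydroxyphenyl)prop-2-en-1-one F1 after a cold acidic quench. F1, used in excess because its two free ring positions are equivalent, is then C-alkylated with Mannich salt 6 by way of 11 (NaOAc, MeCN–AcOH, rt), the known coupling of acylphloroglucinols with pyrone Mannich bases. This comes back to the route at chalcone 14.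

Step 7. The acidic pyrone hydroxyl may tie up the catalyst base so that the closure runs through a poorly organised ion pair, giving low facial selectivity and an unfavourable ratio of closure through the 2′- and 6′-hydroxyls; reversible ring opening may also erode the configuration. In the fallback, chalcone 14 is closed without a chiral catalyst (NaOAc, EtOH, reflux) and racemic 8-[(6-ethyl-4-hydroxy-5-methyl-2-oxo-2H-pyran-3-yl)methyl]-5,7-dihydroxy-2-phenylchroman-4-one F2 is separated from its 6-substituted isomer on silica. F2 is resolved by preparative HPLC on an amylose tris(3,5-dimethylphenylcarbamate) phase, which comes back to the route at 15. The unwanted enantiomer and the regioisomer can be reopened to 14 with cold aqueous KOH followed by fast acidification and used again.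

Step 4. The dianion may add in the conjugate sense to the cinnamoyl unit, or the poorly soluble dianion may acylate incompletely. In the fallback, dianion 9, generated from 7 as before, is added to (E)-cinnamaldehyde (THF, −78 °C, 1,2-addition, mild citric acid quench) to give racemic 4-hydroxy-6-[(E)-2-hydroxy-4-phenylbut-3-enyl]-2H-pyran-2-one F3. Selective oxidation of the allylic alcohol with MnO2 in acetone at rt comes back to the route at pyrone 10.

**Further compounds**

F1 | step 6 | (E)-3-phenyl-1-(2,4,6-trihydroxyphenyl)prop-2-en-1-one | O=C(/C=C/c1ccccc1)c1c(O)cc(O)cc1O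
F2 | step 7 | racemic 8-[(6-ethyl-4-hydroxy-5-methyl-2-oxo-2H-pyran-3-yl)methyl]-5,7-dihydroxy-2-phenylchroman-4-one | CCc1oc(=O)c(Cc2c(O)cc(O)c3c2OC(c2ccccc2)CC3=O)c(O)c1C
F3 | step 4 | racemic 4-hydroxy-6-[(E)-2-hydroxy-4-phenylbut-3-enyl]-2H-pyran-2-one | OC(Cc1cc(O)cc(=O)o1)/C=C/c1ccccc1
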